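The plan rests on disconnecting the O1–C2 bond of ring C. The 2,3-cis pair (aryl at C2, hydroxyl at C3) is traced back to a cis-epoxide across C2–C3. The phenol oxygen on C8a opens it at benzylic C2 with inversion. One acid-catalysed operation closes ring C, forms O1–C2 and sets C2, while C3 keeps its oxygen. The precursor is the complete ring D–CH2–ring A diarylmethane (ring D is the acylphloroglucinol ring). Its only free phenol lies between the methylene bridge and the epoxide arm, so the bridge must end up on C8. Ring B carries two benzyl carbonates, which hold back ionisation at C2 and leave with the benzyl ethers in one neutral hydrogenolysis.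

Key step: step 16

Remark (stereochemistry): the target is (2R,3R) in ring C and (S) in the side chain. C2 is inverted and C3 retained in step 16, so the oxirane must be the cis (2S,3R) isomer.
Assumption (step 14): the D-glucose-derived spiro-oxazolidinone ketone is taken to convert cis-β-methylstyrene into the (1R,2S)-oxide, so the benzylic (S) centre needed here calls for the L-glucose-derived antipode. This sense is to be confirmed on a model alkene.
Assumption: every compound marked as starting material in the list is taken to be a catalogue chemical.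
Abbreviations:
- Bn = benzyl; TBS = tert-butyldimethylsilyl.
- DBn = 2,6-bis(benzyloxy)-4-methoxy-3-methyl-5-[(2S)-2-methylbutanoyl]benzyl, the ring D benzyl unit.
- ArA(OR) = 4,6-bis(benzyloxy)-3-(DBn)-2-(OR)phenyl, which is ring A bound through the carbon that becomes C4a.

Step 1
Reactants: 1 (S)-2-methylbutanoic acid; 2 2,4,6-trihydroxytoluene
Product: 4 (S)-2-methyl-1-(2,4,6-trihydroxy-3-methylphenyl)butan-1-one, via (S)-2-methylbutanoyl chloride 3 (not isolated)
Conditions: 1, (COCl)2, cat. DMF, CH2Cl2, 0 °C to rt, concentrate; then 2, AlCl3, CH2Cl2/MeNO2, 0 to 35 °C; aq. HCl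
Reagents that add atoms: oxalyl chloride, `O=C(Cl)C(=O)Cl` (its chlorine stands in 3 only)
Why: Friedel–Crafts acylation: the acylium ion attacks one of the two equivalent free carbons of the very electron-rich triol, and because the acid chloride is made under neutral DMF catalysis and the acylation is kept at or below 35 °C the α-stereocentre taken from the chiral pool should not enolise.

Step 2
Reactants: 4 (S)-2-methyl-1-(2,4,6-trihydroxy-3-methylphenyl)butan-1-one
Product: 5 (S)-1-[4,6-bis(benzyloxy)-2-hydroxy-3-methylphenyl]-2-methylbutan-1-one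
Conditions: BnBr (2.1 equiv), K2CO3, acetone, reflux
Reagents that add atoms: benzyl bromide, `BrCc1ccccc1`
Why: Williamson etherification under weak base should follow the known pattern of partial alkylation of 3-methylphloroacylphenones: the unchelated 4-OH and the less crowded 6-OH react, whereas the 2-OH, wedged between methyl and acyl and hydrogen-bonded to the carbonyl, stays free.

Step 3
Reactants: 5 (S)-1-[4,6-bis(benzyloxy)-2-hydroxy-3-methylphenyl]-2-methylbutan-1-one
Product: 6 (S)-1-[4,6-bis(benzyloxy)-2-methoxy-3-methylphenyl]-2-methylbutan-1-one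
Conditions: MeI, K2CO3, DMF, 40 °C
Reagents that add atoms: iodomethane, `CI`
Why: Williamson methylation with a small electrophile in a dipolar aprotic solvent overcomes the chelation of the last phenol, and carbonate is far too weak a base to enolise the crowded, twisted aryl ketone.

Step 4
Reactants: 6 (S)-1-[4,6-bis(benzyloxy)-2-methoxy-3-methylphenyl]-2-methylbutan-1-one
Product: 7 2,6-bis(benzyloxy)-4-methoxy-3-methyl-5-[(2S)-2-methylbutanoyl]benzaldehyde
Conditions: Cl2CHOMe, AgOSO2CF3, CH2Cl2, −78 °C; then aq. NaHCO3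
Reagents that add atoms: dichloromethyl methyl ether, `COC(Cl)Cl`; water, `O`
Why: Rieche formylation strikes the only unsubstituted ring carbon (ortho to both benzyloxy groups, para to methoxy), and silver-salt activation allows −78 °C, where aryl benzyl ethers and the α-stereocentre should survive.

Step 5
Reactants: 7 2,6-bis(benzyloxy)-4-methoxy-3-methyl-5-[(2S)-2-methylbutanoyl]benzaldehyde
Product: 8 (S)-1-[2,4-bis(benzyloxy)-3-(hydroxymethyl)-6-methoxy-5-methylphenyl]-2-methylbutan-1-one (DBn–OH)
Conditions: NaBH4, THF/MeOH, 0 °C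
Reagents that add atoms: none
Why: Chemoselective borohydride reduction: the aldehyde is reduced at 0 °C while the di-ortho-substituted, α-branched ketone is too shielded to react.

Step 6
Reactants: 8 DBn–OH; 9 3,5-bis(benzyloxy)phenol
Product: 10 3,5-bis(benzyloxy)-2-(DBn)phenol (diarylmethane phenol)
Conditions: 9 (3 equiv), BF3·OEt2 (20 mol %), CH2Cl2, −40 to 0 °C
Reagents that add atoms: none
Why: Friedel–Crafts benzylation through the benzylic cation stabilised by three oxygen substituents: ring D has no free carbon and cannot self-condense, and the phenol, used in excess against double alkylation, should react at C2 next to the small OH rather than at C4 between two benzyloxy groups, as it does in known acid-catalysed cinnamylations.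

Step 7
Reactants: 10 3,5-bis(benzyloxy)-2-(DBn)phenol
Product: 11 4,6-bis(benzyloxy)-2-hydroxy-3-(DBn)benzaldehyde
Conditions: MgCl2, Et3N, (CH2O)n, THF, reflux; then 1 M HCl
Reagents that add atoms: formaldehyde (as paraformaldehyde), `C=O`
Why: Casnati–Skattebøl ortho-formylation: the magnesium phenoxide delivers formaldehyde only to an ortho carbon, only one such carbon is left, and hydride transfer to a second formaldehyde gives the aldehyde whose carbon becomes C4.

Step 8
Reactants: 11 4,6-bis(benzyloxy)-2-hydroxy-3-(DBn)benzaldehyde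
Product: 12 4,6-bis(benzyloxy)-2-(tert-butyldimethylsilyloxy)-3-(DBn)benzaldehyde
Conditions: TBSCl, imidazole, cat. DMAP, DMF, 40 °C
Reagents that add atoms: tert-butyldimethylsilyl chloride, `CC(C)(C)[Si](C)(C)Cl`
Why: Standard silylation masks the future O1 through the organometallic, palladium and oxidation steps, and the chloride/imidazole protocol avoids the enol silylation of the ketone that a silyl triflate could cause.

Step 9
Reactants: 12 4,6-bis(benzyloxy)-2-(tert-butyldimethylsilyloxy)-3-(DBn)benzaldehyde
Product: 13 1-[ArA(OTBS)]prop-2-yn-1-ol (both carbinol epimers)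
Conditions: HC≡CMgBr, THF, −20 to 0 °C; then sat. aq. NH4Cl
Reagents that add atoms: ethynylmagnesium bromide, `C#C[Mg]Br`
Why: 1,2-Addition of an alkynyl Grignard reagent to the aldehyde brings in C3 and C2; the shielded ketone is neither attacked nor enolised by this weakly basic nucleophile, and the new carbinol centre is erased in step 10.

Step 10
Reactants: 13 1-[ArA(OTBS)]prop-2-yn-1-ol
Product: 14 1,5-bis(benzyloxy)-3-(tert-butyldimethylsilyloxy)-4-(DBn)-2-(prop-2-yn-1-yl)benzene
Conditions: Et3SiH, CF3CO2H, CH2Cl2, −40 to −10 °C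
Reagents that add atoms: none
Why: Ionic hydrogenation (Kursanov–Parnes type): acid ionises the benzylic-propargylic alcohol on the trioxygenated ring and the silane traps the cation at the benzylic carbon, giving the skipped aryl-propyne without touching ketone, ethers or the terminal alkyne.

Step 11
Reactants: 15 4-iodocatechol
Product: 16 4-iodo-1,2-phenylene bis(benzyl carbonate)
Conditions: BnOCOCl (2.5 equiv), Et3N added last, CH2Cl2, −10 to 0 °C
Reagents that add atoms: benzyl chloroformate, `O=C(Cl)OCc1ccccc1`
Why: Acylation of both phenols with a chloroformate; the benzyl carbonate is as electron-poor as an alkanoate ester, which is what step 16 needs, but leaves by hydrogenolysis, whereas basic ester cleavage would free a 4′-phenoxide able to reopen ring C through a quinone methide and scramble C2.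

Step 12
Reactants: 14 1,5-bis(benzyloxy)-3-(tert-butyldimethylsilyloxy)-4-(DBn)-2-(prop-2-yn-1-yl)benzene; 16 4-iodo-1,2-phenylene bis(benzyl carbonate)
Product: 17 dibenzyl 4-{3-[ArA(OTBS)]prop-1-yn-1-yl}-1,2-phenylene dicarbonate
Conditions: Pd(PPh3)2Cl2 (3 mol %), CuI (5 mol %), Et3N, THF, rt, argon
Reagents that add atoms: none
Why: Sonogashira coupling of an aryl iodide runs at room temperature with a tertiary amine, conditions too mild to isomerise the propargylic CH2 to an allene or to attack the aryl carbonates.

Step 13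
Reactants: 17 dibenzyl 4-{3-[ArA(OTBS)]prop-1-yn-1-yl}-1,2-phenylene dicarbonate
Product: 18 dibenzyl 4-{(Z)-3-[ArA(OTBS)]prop-1-en-1-yl}-1,2-phenylene dicarbonate
Conditions: H2 (1 atm, 1 equiv), Pd/CaCO3 poisoned with Pb(OAc)2, quinoline, EtOAc, rt
Reagents that add atoms: none
Why: Lindlar semihydrogenation adds H2 syn on the poisoned surface and so fixes the Z geometry, while benzyl ethers and benzyl carbonates are left alone at one equivalent of hydrogen.

Step 14
Reactants: 18 dibenzyl 4-{(Z)-3-[ArA(OTBS)]prop-1-en-1-yl}-1,2-phenylene dicarbonate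
Product: 19 dibenzyl 4-{(2S,3R)-3-[ArA(OTBS)methyl]oxiran-2-yl}-1,2-phenylene dicarbonate (cis-epoxide)
Conditions: L-glucose-derived spiro N-(4-methylphenyl)oxazolidinone ketone (antipode of the Shi cis-olefin catalyst, 25 mol %), 2KHSO5·KHSO4·K2SO4, K2CO3, Bu4NHSO4, DME/dimethoxymethane, K2CO3–AcOH buffer pH 8, −10 °C
Reagents that add atoms: potassium peroxymonosulfate, `[K+].[O-]S(=O)(=O)OO`
Why: Shi-type epoxidation of a cis-β-substituted styrene: the chiral dioxirane transfers oxygen in a concerted spiro transition state that preserves the cis geometry, and the attraction between conjugated ring B and the oxazolidinone of the L-series catalyst selects the face that sets C2 as (S) and C3 as (R) in one event.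

Step 15
Reactants: 19 dibenzyl 4-{(2S,3R)-3-[ArA(OTBS)methyl]oxiran-2-yl}-1,2-phenylene dicarbonate
Product: 20 dibenzyl 4-{(2S,3R)-3-[ArA(OH)methyl]oxiran-2-yl}-1,2-phenylene dicarbonate (cis-epoxide phenol)
Conditions: Bu4NF/AcOH (1:1.2), THF, 0 °C; used promptly
Reagents that add atoms: none
Why: Fluoride cleaves the aryl silyl ether within minutes, and the acetic acid buffer keeps the product as the neutral phenol so that neither 5-exo opening by a phenoxide nor attack on the carbonates should occur.

Step 16
Reactants: 20 dibenzyl 4-{(2S,3R)-3-[ArA(OH)methyl]oxiran-2-yl}-1,2-phenylene dicarbonate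
Product: 21 (2R,3R)-5,7-bis(benzyloxy)-2-[3,4-bis(benzyloxycarbonyloxy)phenyl]-8-(DBn)chroman-3-ol
Conditions: (1S)-(+)-camphor-10-sulfonic acid (15 mol %), 4 Å molecular sieves, CH2Cl2, −30 to 0 °C
Reagents that add atoms: none
Why: The sulfonic acid protonates the oxirane oxygen, the C2–O bond loosens because C2 is benzylic, and the neutral phenol oxygen on C8a attacks C2 from the side opposite to the leaving oxygen, after which loss of the proton returns the catalyst. The closest known reaction type is the acid-catalysed intramolecular endo opening of aryl-substituted epoxides by phenols and alcohols, a borderline SN2 etherification already used to make chroman-3-ols and flavan-3-ols. Ring C closes in the 6-endo-tet mode through the new O1–C2 bond. C2 becomes (R) by stereospecific inversion of the (2S) oxirane carbon, C3 stays (R) because its C–O bond is never broken, and so the cis-oxirane is translated into the 2,3-cis flavan-3-ol. The step needs 6-endo instead of 5-exo attack and inversion instead of ionisation: the first is secured by benzylic polarisation under acid (a phenoxide would prefer C3), the second by the two electron-poor carbonate groups on ring B, the apolar solvent and the low temperature, which keep a free C2 cation or quinone methide out of reach. All other phenols are masked and the second ortho carbon of the nucleophilic phenol already bears the bridge, so only one ring and only the C8 isomer can form.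

Step 17
Reactants: 21 (2R,3R)-5,7-bis(benzyloxy)-2-[3,4-bis(benzyloxycarbonyloxy)phenyl]-8-(DBn)chroman-3-ol
Product: 22 (2R,3R)-2-(3,4-dihydroxyphenyl)-8-{2,6-dihydroxy-4-methoxy-3-methyl-5-[(2S)-2-methylbutanoyl]benzyl}chroman-3,5,7-triol (target)
Conditions: H2 (1 atm), Pd(OH)2/C, THF/MeOH, rt, degassed work-up
Reagents that add atoms: none
Why: Catalytic hydrogenolysis removes four benzyl ethers and, through loss of CO2 from the carbonic half-esters, both benzyl carbonates in one neutral operation, so that C2, the air-sensitive catechol and the α-stereocentre never meet base, while the O1–C2 bond and the chelated ketone are known to tolerate these conditions in the flavan-3-ol and acylphloroglucinol series.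

Compound list
1 | (S)-2-methylbutanoic acid | `CC[C@H](C)C(=O)O` | starting material
2 | 2,4,6-trihydroxytoluene | `Cc1c(O)cc(O)cc1O` | starting material
3 | (S)-2-methylbutanoyl chloride | `CC[C@H](C)C(=O)Cl` | intermediate (not isolated)
4 | (S)-2-methyl-1-(2,4,6-trihydroxy-3-methylphenyl)butan-1-one | `CC[C@H](C)C(=O)c1c(O)cc(O)c(C)c1O` | intermediate
5 | (S)-1-[4,6-bis(benzyloxy)-2-hydroxy-3-methylphenyl]-2-methylbutan-1-one | `CC[C@H](C)C(=O)c1c(OCc2ccccc2)cc(OCc2ccccc2)c(C)c1O` | intermediate
6 | (S)-1-[4,6-bis(benzyloxy)-2-methoxy-3-methylphenyl]-2-methylbutan-1-one | `CC[C@H](C)C(=O)c1c(OCc2ccccc2)cc(OCc2ccccc2)c(C)c1OC` | intermediate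
7 | 2,6-bis(benzyloxy)-4-methoxy-3-methyl-5-[(2S)-2-methylbutanoyl]benzaldehyde | `CC[C@H](C)C(=O)c1c(OCc2ccccc2)c(C=O)c(OCc2ccccc2)c(C)c1OC` | intermediate
8 | (S)-1-[2,4-bis(benzyloxy)-3-(hydroxymethyl)-6-methoxy-5-methylphenyl]-2-methylbutan-1-one | `CC[C@H](C)C(=O)c1c(OCc2ccccc2)c(CO)c(OCc2ccccc2)c(C)c1OC` | intermediate
9 | 3,5-bis(benzyloxy)phenol | `Oc1cc(OCc2ccccc2)cc(OCc2ccccc2)c1` | starting material
10 | 3,5-bis(benzyloxy)-2-(DBn)phenol | `CC[C@H](C)C(=O)c1c(OCc2ccccc2)c(Cc3c(O)cc(OCc4ccccc4)cc3OCc5ccccc5)c(OCc2ccccc2)c(C)c1OC` | intermediate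
11 | 4,6-bis(benzyloxy)-2-hydroxy-3-(DBn)benzaldehyde | `CC[C@H](C)C(=O)c1c(OCc2ccccc2)c(Cc3c(O)c(C=O)c(OCc4ccccc4)cc3OCc5ccccc5)c(OCc2ccccc2)c(C)c1OC` | intermediate
12 | 4,6-bis(benzyloxy)-2-(tert-butyldimethylsilyloxy)-3-(DBn)benzaldehyde | `CC[C@H](C)C(=O)c1c(OCc2ccccc2)c(Cc3c(O[Si](C)(C)C(C)(C)C)c(C=O)c(OCc4ccccc4)cc3OCc5ccccc5)c(OCc2ccccc2)c(C)c1OC` | intermediate
13 | 1-[ArA(OTBS)]prop-2-yn-1-ol, both carbinol epimers | `CC[C@H](C)C(=O)c1c(OCc2ccccc2)c(Cc3c(O[Si](C)(C)C(C)(C)C)c(C(O)C#C)c(OCc4ccccc4)cc3OCc5ccccc5)c(OCc2ccccc2)c(C)c1OC` | intermediate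
14 | 1,5-bis(benzyloxy)-3-(tert-butyldimethylsilyloxy)-4-(DBn)-2-(prop-2-yn-1-yl)benzene | `CC[C@H](C)C(=O)c1c(OCc2ccccc2)c(Cc3c(O[Si](C)(C)C(C)(C)C)c(CC#C)c(OCc4ccccc4)cc3OCc5ccccc5)c(OCc2ccccc2)c(C)c1OC` | intermediate
15 | 4-iodocatechol | `Oc1ccc(I)cc1O` | starting material
16 | 4-iodo-1,2-phenylene bis(benzyl carbonate) | `O=C(OCc1ccccc1)Oc1ccc(I)cc1OC(=O)OCc1ccccc1` | intermediate
17 | dibenzyl 4-{3-[ArA(OTBS)]prop-1-yn-1-yl}-1,2-phenylene dicarbonate | `CC[C@H](C)C(=O)c1c(OCc2ccccc2)c(Cc3c(O[Si](C)(C)C(C)(C)C)c(CC#Cc6ccc(OC(=O)OCc7ccccc7)c(OC(=O)OCc7ccccc7)c6)c(OCc4ccccc4)cc3OCc5ccccc5)c(OCc2ccccc2)c(C)c1OC` | intermediate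
18 | dibenzyl 4-{(Z)-3-[ArA(OTBS)]prop-1-en-1-yl}-1,2-phenylene dicarbonate | `CC[C@H](C)C(=O)c1c(OCc2ccccc2)c(Cc3c(O[Si](C)(C)C(C)(C)C)c(C/C=C\c6ccc(OC(=O)OCc7ccccc7)c(OC(=O)OCc7ccccc7)c6)c(OCc4ccccc4)cc3OCc5ccccc5)c(OCc2ccccc2)c(C)c1OC` | intermediate
19 | dibenzyl 4-{(2S,3R)-3-[ArA(OTBS)methyl]oxiran-2-yl}-1,2-phenylene dicarbonate | `CC[C@H](C)C(=O)c1c(OCc2ccccc2)c(Cc3c(O[Si](C)(C)C(C)(C)C)c(C[C@H]6O[C@H]6c7ccc(OC(=O)OCc8ccccc8)c(OC(=O)OCc8ccccc8)c7)c(OCc4ccccc4)cc3OCc5ccccc5)c(OCc2ccccc2)c(C)c1OC` | intermediate
20 | dibenzyl 4-{(2S,3R)-3-[ArA(OH)methyl]oxiran-2-yl}-1,2-phenylene dicarbonate (key-step precursor) | `CC[C@H](C)C(=O)c1c(OCc2ccccc2)c(Cc3c(O)c(C[C@H]6O[C@H]6c7ccc(OC(=O)OCc8ccccc8)c(OC(=O)OCc8ccccc8)c7)c(OCc4ccccc4)cc3OCc5ccccc5)c(OCc2ccccc2)c(C)c1OC` | intermediate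
21 | (2R,3R)-5,7-bis(benzyloxy)-2-[3,4-bis(benzyloxycarbonyloxy)phenyl]-8-(DBn)chroman-3-ol (key-step product) | `CC[C@H](C)C(=O)c1c(OCc2ccccc2)c(Cc3c(OCc4ccccc4)cc(OCc5ccccc5)c6c3O[C@H](c7ccc(OC(=O)OCc8ccccc8)c(OC(=O)OCc8ccccc8)c7)[C@H](O)C6)c(OCc2ccccc2)c(C)c1OC` | intermediate
22 | (2R,3R)-2-(3,4-dihydroxyphenyl)-8-{2,6-dihydroxy-4-methoxy-3-methyl-5-[(2S)-2-methylbutanoyl]benzyl}chroman-3,5,7-triol | `CC[C@H](C)C(=O)c1c(O)c(Cc2c(O)cc(O)c3c2O[C@H](c2ccc(O)c(O)c2)[C@H](O)C3)c(O)c(C)c1OC` | target

Total step count: 17. Longest linear sequence: 16 (steps 1–10 and 12–17, from 1 and 2).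

Steps most likely to fail

Step 16.
- What may go wrong: in a cis-oxirane the aryl ring is twisted out of conjugation, so benzylic assistance is weaker than in the trans series. Competing 5-exo attack at C3, partial ionisation at C2 with loss of the inversion, or a hydride shift of the protonated oxirane could then erode the outcome.
- The fallback sets out from 8 and comes back at 22. It gives up the ring closure and grafts ring D onto a ready-made ring C.
- Commercial (−)-epicatechin is benzylated on its four phenols (BnBr, K2CO3, DMF) to 5,7,3′,4′-tetra-O-benzyl-(−)-epicatechin F1.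
- F1, in excess, is alkylated by the cation from 8 (BF3·OEt2, CH2Cl2, −40 °C). The attack should fall at C8, the position that benzylated flavan-3-ols offer preferentially to carbon electrophiles in interflavan bond formation. This gives the hexa-O-benzyl ether of the target F2, and any C6 isomer is removed by chromatography.
- Hydrogenolysis over Pd(OH)2/C as in step 17 then gives 22.

Step 14.
- What may go wrong: poor facial selectivity, because the non-conjugated substituent is unusually bulky; slow conversion of a large lipophilic substrate in the aqueous-organic medium; slow hydrolytic loss of a carbonate in the buffer.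
- The fallback sets out from 18 and comes back at 19. It replaces the organocatalytic dioxirane by metal-oxo transfer.
- This is a Jacobsen–Katsuki epoxidation with (S,S)-N,N′-bis(3,5-di-tert-butylsalicylidene)-1,2-cyclohexanediaminomanganese chloride, mCPBA and N-methylmorpholine N-oxide in CH2Cl2 at −78 °C, homogeneous and water-free.
- The (S,S) antipode is the one that turns indene into its (1S,2R)-oxide, which is the same benzylic sense.
- Leakage of the stepwise radical pathway to the trans series gives a diastereomer that chromatography should remove.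
- The fallback makes no compound outside the list (entry F0).

Step 6.
- What may go wrong: attack at the carbon between the two benzyloxy groups, double alkylation of the phenol, or acid-induced loss of a benzyl group next to the cation.
- The fallback sets out from 7 (together with 9) and comes back at 10. It skips step 5 and replaces the free cation by a boron template.
- Compounds 7, 9 and PhB(OH)2 with catalytic propanoic acid in refluxing toluene (water separator) condense strictly ortho to the phenol oxygen. The product is 5,7-bis(benzyloxy)-2-phenyl-4-aryl-4H-1,3,2-benzodioxaborin F3, in which the aryl group is ring D.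
- Et3SiH/CF3CO2H in CH2Cl2 then ionises the doubly benzylic C–O bond and reduces it to the CH2 bridge. Aqueous work-up frees the phenol 10.

Further compounds
F1 | step 16 | 5,7,3′,4′-tetra-O-benzyl-(−)-epicatechin | `c1c(OCc3ccccc3)cc(OCc3ccccc3)c2c1O[C@H](c1ccc(OCc3ccccc3)c(OCc3ccccc3)c1)[C@H](O)C2`
F2 | step 16 | (2R,3R)-5,7-bis(benzyloxy)-2-[3,4-bis(benzyloxy)phenyl]-8-(DBn)chroman-3-ol | `CC[C@H](C)C(=O)c1c(OCc2ccccc2)c(Cc3c(OCc4ccccc4)cc(OCc5ccccc5)c6c3O[C@H](c7ccc(OCc8ccccc8)c(OCc8ccccc8)c7)[C@H](O)C6)c(OCc2ccccc2)c(C)c1OC`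
F0 | step 14 | none | none
F3 | step 6 | 5,7-bis(benzyloxy)-2-phenyl-4-{2,6-bis(benzyloxy)-4-methoxy-3-methyl-5-[(2S)-2-methylbutanoyl]phenyl}-4H-1,3,2-benzodioxaborin, both C4 epimers | `CC[C@H](C)C(=O)c1c(OCc2ccccc2)c(C3OB(c4ccccc4)Oc4cc(OCc5ccccc5)cc(OCc5ccccc5)c34)c(OCc2ccccc2)c(C)c1OC`
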